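**Conventions.** Bicycle numbering: C1 and C5 are the bridgeheads; ring A = C1, C2, O3, C4, C5; ring B = C1, C5, C6, O7, C8. ArA = 4-hydroxy-3-methoxyphenyl (on C2); ArB = 3-hydroxy-4,5-dimethoxyphenyl (on C6). ArA-Si = 3-methoxy-4-(triisopropylsilyloxy)phenyl and ArB-Si = 3,4-dimethoxy-5-(triisopropylsilyloxy)phenyl are their triisopropylsilyl (TIPS) ethers. Acyclic and monocyclic intermediates keep these atom labels in the discussion.

Assumption: compounds 1, 4, 7 and 10 are bought, and the aldol of step 7 is taken to follow the facial sense of a magnesium-chelated Z-enolate attacked opposite the benzyl group of the auxiliary.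

## Analysis of the target

Compound 22 is a 2,6-diaryl-3,7-dioxabicyclo[3.3.0]octane: two tetrahydrofuran rings, ring A and ring B, fused cis along C1–C5. It carries four contiguous stereocentres, (1R,2S,5R,6S); the bridgehead hydrogens are cis, and each aryl group lies on the convex (exo) face, cis to the neighbouring bridgehead hydrogen. The core would be C2-symmetric, but ArA on C2 and ArB on C6 differ, so the two halves must be brought in separately and placed correctly. The sensitive groups are the two free phenols and the two benzylic ether carbons. C2–O3 stands para to an oxygen and ionises under acid in a quinone-methide-like way, which epimerises C2, and both benzylic C–O bonds are open to hydrogenolysis. The difficulty is to set four adjacent centres on a small bicycle with both aryl groups exo under kinetic control, since acid equilibration of such ethers is expected to give exo/endo mixtures. The strategy rests on one feature: C2 is a benzylic ether carbon lying δ to C1 along C1–C5–C4–O3–C2. A ketone at C1 in a preformed ring B can therefore reach H–C2 through a seven-membered transition state, bond C1 to C2 to close ring A, and leave only a bridgehead hydroxyl to remove.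

## Retrosynthetic reasoning

**22 to 21 (O–Si bonds).** The phenols are masked as TIPS ethers in 21 and released last by buffered desilylation, which needs neither acid nor hydrogen. TIPS is preferred to a smaller silyl group because steps 3, 4 and 8 use alkoxide, hydroxide and hydroperoxide, which a less hindered aryl silyl ether would not survive reliably.

**21 to 19 by way of 20 (C1–H from C1–O).** The bridgehead hydrogen is traced back to the tertiary hydroxyl of 19, because the ring closure that makes C1–C2 needs a carbonyl at C1. The hydroxyl is removed as the oxalate 20 by a radical chain. The forward step must deliver hydrogen to C1 with cis ring fusion, which the strain of a trans-fused bicyclo[3.3.0]octane should enforce. C2, C5 and C6 are not touched.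

**19 to 18 (C1–C2).** This is the one ring A bond that can be formed without ionising a benzylic carbon: closures at C2–O3 would pass through a C2 cation and lose control of the aryl orientation. Cutting C1–C2 reduces the bicycle to the monocyclic furanone 18 with only two stereocentres, and turns the ArA half into a plain benzyl ether. The forward reaction has to abstract hydrogen only at C2, close the five-membered ring, and place ArA exo.

**18 to 17 (O7–C8).** Ring B is opened at the ether bond to the hydroxy diazoketone 17. Carbenoid O–H insertion closes it under neutral conditions. A base-mediated O-alkylation would expose a β-hydroxy, β-alkoxy ketone to retro-aldol cleavage and elimination.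

**17 to 15 to 13 (C1–C8, then the acyl–N bond).** The diazomethyl carbon is added to the carboxyl group of hydroxy acid 15 through the mixed anhydride 16. Acid 15 comes from imide 13 by cleavage of the auxiliary, which is recovered as 7.

**13 to 9 and 11 (C5–C6).** This aldol bond joins the ArB half, aldehyde 11, to the three-carbon chain that already carries the ArA benzyl ether, imide 9. It sets C5 and C6 in one step. The anti relationship is required because it maps onto the trans arrangement in 18, and the absolute sense comes from auxiliary 7.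

**9 to 6 and 7; 6 to 5 to 3 and 4 (acyl–N and C4–O3).** The ether oxygen O3 is attached to C4 by conjugate addition of benzylic alcohol 3 to acrylate 4. A methyl ester is used so that ester 5 can be cleaved to acid 6 with hydroxide; the electron-rich benzyl ether would not survive the acid needed for a tert-butyl ester.

**3 to 2 to 1, and 11 to 10 (O–Si).** Starting from aldehyde 1 allows the phenol to be silylated cleanly before the benzylic hydroxyl exists. Aldehyde 10 is silylated directly.

## Alternatives that were turned down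

**Alternative 1:** The skeleton is cut at C5–C6 and C1–C2 around a chiral butenolide. In the key step the lithiated dithiane A3 adds to the β-carbon (C5) of the menthyloxy butenolide A2 anti to the menthyloxy group, and the lactone enolate is trapped at C1 by aldehyde A4, trans to the new substituent, giving A1.
- For it: three components are joined in one flask, both bridgehead centres are set with absolute control from an inexpensive acetal, and the reaction type is well established on γ-alkoxybutenolides. On convergence and on step count to the full carbon skeleton it is stronger than the chosen route.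
- Against it for this target: C6 enters as a dithioketal carbon with no configuration and C2 as an uncontrolled carbinol. The route must then unmask the dithioketal beside electron-rich arenes, reduce the ketone, lactone and acetal, and close both rings by cyclodehydration through benzylic cations. C2 and C6 are thus fixed last, under acid, where exo and endo isomers interconvert. The benzyl ethers must finally be removed by hydrogenolysis (H2, Pd/C) next to two benzylic ring C–O bonds.
- Comparison: the chosen route is more linear, but it sets C6 in the aldol and C2 in a neutral, kinetically controlled closure, and never exposes the benzylic ethers to acid.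

**Alternative 2:** C1–C5 is made together with a temporary C2–C6 bond. In the key step the triplet-sensitised ferulate ester A6, bound to a chiral Lewis acid, adds to the alkene of the cinnamyl ether A7 to give the all-trans cyclobutane A5. The ester is then reduced, the primary silyl ether removed, and the C2–C6 bond cleaved oxidatively while the two hydroxymethyl oxygens close rings A and B.
- For it: both halves come from simple cinnamyl units and are joined in a single step, and the trans arrangement of C4 and C8 on the cyclobutane translates into the cis ring fusion. On paper it is the shortest route.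
- Against it: two electronically similar β-aryl alkenes must cross-react in preference to homodimerisation, in one regiochemistry, without E/Z scrambling. A simple ester binds a Lewis acid only weakly and through one point, and a β-alkyl styrene is a poor partner. The oxidative scission erases the configurations at C2 and C6, which must be re-set in a cationic trapping step, with over-oxidation of the electron-rich rings as a further hazard.
- Comparison: the chosen route gives up step economy for reaction types established on their substrate classes and for a named control element at each of the four centres.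

**Alternative 3:** Only C1–C5 is cut. The eight-membered diolide A9 is doubly deprotonated at C1 and C5 and oxidised by one electron (divalent copper or an anode) to couple the two enolate carbons across the ring, giving the bis-lactone A8 with both five-membered rings closed.
- For it: C2 and C6 are set early and independently by reliable asymmetric syntheses of β-hydroxy acids, so on control of these two centres it is equal or stronger, and the two aryl groups are told apart without effort.
- Against it: A9 is a medium-ring diolide of two different β-hydroxy acids, whose formation competes with β-lactones, oligomers and dehydration. Each ester enolate carries a benzylic β-acyloxy leaving group, so fragmentation to cinnamates should outrun oxidation. The enolate carbons are held far apart across the ring. A8 then needs both lactone carbonyls, C4 and C8, reduced fully to methylene, which passes through ring-opened intermediates.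
- Comparison: the key step fights an elimination built into its substrate. In the chosen route the only enolate with a β-leaving group is a chelated imide enolate with a poor alkoxide leaving group.

Key step: step 11

## Route

Step 1
Reactants: 1 vanillin (4-hydroxy-3-methoxybenzaldehyde)
Product: 2 3-methoxy-4-(triisopropylsilyloxy)benzaldehyde
Conditions: TIPSCl, imidazole, DMF, rt
Reagents that add atoms: triisopropylsilyl chloride, CC(C)[Si](Cl)(C(C)C)C(C)C
Why: Silyl ether formation at the phenol; the hindered TIPS ether is chosen because it should survive the alkoxide, hydroxide and hydroperoxide of steps 3, 4 and 8.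

Step 2
Reactants: 2 3-methoxy-4-(triisopropylsilyloxy)benzaldehyde
Product: 3 [3-methoxy-4-(triisopropylsilyloxy)phenyl]methanol
Conditions: NaBH4, MeOH/THF, 0 °C
Reagents that add atoms: none
Why: Borohydride reduction of the aldehyde; reducing after silylation avoids having to distinguish the phenol from the benzylic hydroxyl.

Step 3
Reactants: 3 [3-methoxy-4-(triisopropylsilyloxy)phenyl]methanol; 4 methyl acrylate
Product: 5 methyl 3-{[3-methoxy-4-(triisopropylsilyloxy)benzyl]oxy}propanoate
Conditions: NaH (10 mol%), methyl acrylate (3 equiv), THF, 0 °C to rt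
Reagents that add atoms: none
Why: Base-catalysed oxa-Michael addition of the benzylic alkoxide to the acrylate, which makes the C4–O3 ether bond; the ester enolate is protonated by 3 and regenerates the alkoxide, so only catalytic base is present.

Step 4
Reactants: 5 methyl 3-{[3-methoxy-4-(triisopropylsilyloxy)benzyl]oxy}propanoate
Product: 6 3-{[3-methoxy-4-(triisopropylsilyloxy)benzyl]oxy}propanoic acid
Conditions: LiOH·H2O, THF/MeOH/H2O, 0 °C to rt; then 1 M HCl to pH 4 at 0 °C
Reagents that add atoms: lithium hydroxide (hydroxide oxygen), [Li+].[OH-]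
Why: Ester saponification; hydroxide is used because the 4-silyloxybenzyl ether is acid-labile in the manner of a p-methoxybenzyl ether.

Step 5
Reactants: 6 3-{[3-methoxy-4-(triisopropylsilyloxy)benzyl]oxy}propanoic acid; 7 (4S)-4-benzyl-1,3-oxazolidin-2-one
Product: 9 (4S)-4-benzyl-3-(3-{[3-methoxy-4-(triisopropylsilyloxy)benzyl]oxy}propanoyl)-1,3-oxazolidin-2-one, via mixed pivalic anhydride 8 (not isolated)
Conditions: PivCl, Et3N, THF, −20 °C; then 7, LiCl, −20 °C to rt
Reagents that add atoms: pivaloyl chloride, CC(C)(C)C(=O)Cl (supplies the pivaloyl group of 8 only; none of it stays in 9)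
Why: N-Acylation of the oxazolidinone through the mixed anhydride, which is attacked at its less hindered carbonyl by the LiCl-activated oxazolidinone; no stereocentre is formed.

Step 6
Reactants: 10 3-hydroxy-4,5-dimethoxybenzaldehyde
Product: 11 3,4-dimethoxy-5-(triisopropylsilyloxy)benzaldehyde
Conditions: TIPSCl, imidazole, DMF, rt
Reagents that add atoms: triisopropylsilyl chloride, CC(C)[Si](Cl)(C(C)C)C(C)C
Why: Silyl ether formation at the phenol, as in step 1.

Step 7
Reactants: 9 (4S)-4-benzyl-3-(3-{[3-methoxy-4-(triisopropylsilyloxy)benzyl]oxy}propanoyl)-1,3-oxazolidin-2-one; 11 3,4-dimethoxy-5-(triisopropylsilyloxy)benzaldehyde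
Product: 13 (4S)-4-benzyl-3-[(2R,3S)-3-hydroxy-3-(ArB-Si)-2-{[(ArA-Si)methoxy]methyl}propanoyl]-1,3-oxazolidin-2-one, via O-trimethylsilyl aldol adduct 12 (not isolated)
Conditions: MgCl2 (20 mol%), Et3N, TMSCl, EtOAc, 23 °C; then citric acid, MeOH, 0 °C
Reagents that add atoms: chlorotrimethylsilane, C[Si](C)(C)Cl (silyl group of 12 only; removed again before 13 is isolated)
Why: Magnesium-halide-catalysed direct anti-aldol reaction of an N-acyloxazolidinone: soft enolisation of the MgCl2-chelated imide gives the chelated Z-enolate, which should add to the aryl aldehyde on the face opposite the benzyl group (C5 as R) through a boat-like transition state (anti, C6 as S). Silylation of the aldolate by TMSCl releases the catalyst and blocks retro-aldol; the mild methanolysis removes only the trimethylsilyl group.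

Step 8
Reactants: 13 (4S)-4-benzyl-3-[(2R,3S)-3-hydroxy-3-(ArB-Si)-2-{[(ArA-Si)methoxy]methyl}propanoyl]-1,3-oxazolidin-2-one
Product: 15 (2R,3S)-3-hydroxy-3-(ArB-Si)-2-{[(ArA-Si)methoxy]methyl}propanoic acid, via peroxy acid 14 (not isolated)
Conditions: LiOH, 30% H2O2, THF/H2O, 0 °C; then aq. Na2SO3; then 1 M HCl to pH 4
Reagents that add atoms: hydrogen peroxide, OO
Why: Hydroperoxide cleavage of the N-acyloxazolidinone at the exocyclic carbonyl, followed by sulfite reduction of the peroxy acid; the auxiliary 7 is released and C5 and C6 are not affected.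

Step 9
Reactants: 15 (2R,3S)-3-hydroxy-3-(ArB-Si)-2-{[(ArA-Si)methoxy]methyl}propanoic acid
Product: 17 (3R,4S)-1-diazo-4-hydroxy-4-(ArB-Si)-3-{[(ArA-Si)methoxy]methyl}butan-2-one, via mixed isobutyl carbonic anhydride 16 (not isolated)
Conditions: i-BuOCOCl, N-methylmorpholine, THF, −20 °C; then CH2N2, Et2O, −20 to 0 °C
Reagents that add atoms: diazomethane, C=[N+]=[N-]; isobutyl chloroformate, CC(C)COC(=O)Cl (in 16 only)
Why: Acylation of diazomethane by a mixed carbonic anhydride (first stage of an Arndt–Eistert sequence), which adds C8; at −20 °C the carboxylate should react with the chloroformate much faster than the hindered secondary hydroxyl.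

Step 10
Reactants: 17 (3R,4S)-1-diazo-4-hydroxy-4-(ArB-Si)-3-{[(ArA-Si)methoxy]methyl}butan-2-one
Product: 18 (4R,5S)-5-(ArB-Si)-4-{[(ArA-Si)methoxy]methyl}dihydrofuran-3(2H)-one
Conditions: Rh2(OAc)4 (1 mol%), CH2Cl2, rt, slow addition of 17
Reagents that add atoms: none
Why: Intramolecular O–H insertion of a rhodium carbenoid: Rh2(OAc)4 (divalent rhodium) turns the diazoketone into an electrophilic carbenoid at C8, the C6 hydroxyl attacks it, and proton transfer closes ring B under neutral conditions. C5 and C6 are untouched, so the trans relation follows from the anti-aldol.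

Step 11
Reactants: 18 (4R,5S)-5-(ArB-Si)-4-{[(ArA-Si)methoxy]methyl}dihydrofuran-3(2H)-one
Product: 19 (1S,2R,5R,6S)-2-(ArA-Si)-6-(ArB-Si)-3,7-dioxabicyclo[3.3.0]octan-1-ol
Conditions: hν (λ > 300 nm, Pyrex-filtered medium-pressure Hg lamp), degassed benzene (0.005 M), 20 °C
Reagents that add atoms: none
Why: Norrish–Yang photocyclisation: n→π* excitation of the C1 carbonyl, at wavelengths where the arenes do not absorb, gives an oxygen-centred radical that takes the hydrogen from C2 through a seven-membered transition state (1,6-hydrogen transfer); that C–H bond is weakened by both O3 and ArA. The only hydrogen that is formally γ, H-6, is held in ring B pointing away from the carbonyl oxygen, so abstraction should be site-selective. The resulting ketyl–benzyl 1,5-biradical closes ring A by radical recombination between C1 and C2, a five-membered ring closure that gives the tetrahydrofuran-3-ol. The closest known reaction type is the Yang cyclisation of β-alkoxy ketones to tetrahydrofuran-3-ols by δ-hydrogen abstraction. C1 is controlled by the tether: C5–C4–O3 can deliver C2 only to the face of C1 on which C4 sits, trans to ArB, so the fusion is cis and the hydroxyl ends on the convex face. C2 is controlled in the closure itself: the planar benzylic radical can rotate before bonding and should bond with ArA turned away from C8 and the concave face, which places ArA exo as in 22. The step needs chemoselectivity over α-cleavage of the furanone and over reverse hydrogen transfer; the activated, well-placed C2–H bond and the dilute, oxygen-free, non-polar medium are what should secure it.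

Step 12
Reactants: 19 (1S,2R,5R,6S)-2-(ArA-Si)-6-(ArB-Si)-3,7-dioxabicyclo[3.3.0]octan-1-ol
Product: 20 (1S,2R,5R,6S)-2-(ArA-Si)-6-(ArB-Si)-3,7-dioxabicyclo[3.3.0]octan-1-yl methyl oxalate
Conditions: ClCOCO2Me, Et3N, DMAP (cat.), CH2Cl2, 0 °C to rt
Reagents that add atoms: methyl chlorooxoacetate, COC(=O)C(=O)Cl
Why: Acylation of the tertiary bridgehead alcohol by a small, highly electrophilic acid chloride under nucleophilic catalysis; an oxalate, unlike a xanthate, cannot undergo thermal syn-elimination.

Step 13
Reactants: 20 (1S,2R,5R,6S)-2-(ArA-Si)-6-(ArB-Si)-3,7-dioxabicyclo[3.3.0]octan-1-yl methyl oxalate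
Product: 21 (1R,2S,5R,6S)-2-(ArA-Si)-6-(ArB-Si)-3,7-dioxabicyclo[3.3.0]octane
Conditions: Bu3SnH, AIBN (cat.), toluene, 110 °C
Reagents that add atoms: none
Why: Radical deoxygenation of a tertiary methyl oxalate: the stannyl radical adds to the oxalate carbonyl, C1–O β-scission gives the tertiary C1 radical, and hydrogen transfer from Bu3SnH to the convex face restores the cis-fused bicycle, so hydrogen replaces the hydroxyl with retention. C2, C5 and C6 are not involved.

Step 14
Reactants: 21 (1R,2S,5R,6S)-2-(ArA-Si)-6-(ArB-Si)-3,7-dioxabicyclo[3.3.0]octane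
Product: 22 (1R,2S,5R,6S)-2-(4-hydroxy-3-methoxyphenyl)-6-(3-hydroxy-4,5-dimethoxyphenyl)-3,7-dioxabicyclo[3.3.0]octane
Conditions: Bu4NF, AcOH, THF, 0 °C
Reagents that add atoms: none
Why: Fluoride cleavage of both aryl silyl ethers; acetic acid buffers the phenoxides so that the 4-oxidobenzyl ether at C2 cannot open to a quinone methide and epimerise.

## Compound list

1 | vanillin (4-hydroxy-3-methoxybenzaldehyde) | COc1cc(C=O)ccc1O | starting material
2 | 3-methoxy-4-(triisopropylsilyloxy)benzaldehyde | COc1cc(C=O)ccc1O[Si](C(C)C)(C(C)C)C(C)C | intermediate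
3 | [3-methoxy-4-(triisopropylsilyloxy)phenyl]methanol | COc1cc(CO)ccc1O[Si](C(C)C)(C(C)C)C(C)C | intermediate
4 | methyl acrylate | C=CC(=O)OC | starting material
5 | methyl 3-{[3-methoxy-4-(triisopropylsilyloxy)benzyl]oxy}propanoate | COC(=O)CCOCc1ccc(O[Si](C(C)C)(C(C)C)C(C)C)c(OC)c1 | intermediate
6 | 3-{[3-methoxy-4-(triisopropylsilyloxy)benzyl]oxy}propanoic acid | OC(=O)CCOCc1ccc(O[Si](C(C)C)(C(C)C)C(C)C)c(OC)c1 | intermediate
7 | (4S)-4-benzyl-1,3-oxazolidin-2-one | O=C1N[C@@H](Cc2ccccc2)CO1 | starting material
8 | mixed anhydride of 6 with pivalic acid | CC(C)(C)C(=O)OC(=O)CCOCc1ccc(O[Si](C(C)C)(C(C)C)C(C)C)c(OC)c1 | intermediate (not isolated)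
9 | (4S)-4-benzyl-3-(3-{[3-methoxy-4-(triisopropylsilyloxy)benzyl]oxy}propanoyl)-1,3-oxazolidin-2-one | O=C(CCOCc1ccc(O[Si](C(C)C)(C(C)C)C(C)C)c(OC)c1)N1[C@@H](Cc2ccccc2)COC1=O | intermediate
10 | 3-hydroxy-4,5-dimethoxybenzaldehyde | COc1cc(C=O)cc(O)c1OC | starting material
11 | 3,4-dimethoxy-5-(triisopropylsilyloxy)benzaldehyde | COc1cc(C=O)cc(O[Si](C(C)C)(C(C)C)C(C)C)c1OC | intermediate
12 | O-trimethylsilyl ether of 13 | O=C(N1[C@@H](Cc2ccccc2)COC1=O)[C@H](COCc1ccc(O[Si](C(C)C)(C(C)C)C(C)C)c(OC)c1)[C@H](O[Si](C)(C)C)c1cc(OC)c(OC)c(O[Si](C(C)C)(C(C)C)C(C)C)c1 | intermediate (not isolated)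
13 | (4S)-4-benzyl-3-[(2R,3S)-3-hydroxy-3-(ArB-Si)-2-{[(ArA-Si)methoxy]methyl}propanoyl]-1,3-oxazolidin-2-one | O=C(N1[C@@H](Cc2ccccc2)COC1=O)[C@H](COCc1ccc(O[Si](C(C)C)(C(C)C)C(C)C)c(OC)c1)[C@H](O)c1cc(OC)c(OC)c(O[Si](C(C)C)(C(C)C)C(C)C)c1 | intermediate
14 | (2R,3S)-3-hydroxy-3-(ArB-Si)-2-{[(ArA-Si)methoxy]methyl}propaneperoxoic acid | OOC(=O)[C@H](COCc1ccc(O[Si](C(C)C)(C(C)C)C(C)C)c(OC)c1)[C@H](O)c1cc(OC)c(OC)c(O[Si](C(C)C)(C(C)C)C(C)C)c1 | intermediate (not isolated)
15 | (2R,3S)-3-hydroxy-3-(ArB-Si)-2-{[(ArA-Si)methoxy]methyl}propanoic acid | OC(=O)[C@H](COCc1ccc(O[Si](C(C)C)(C(C)C)C(C)C)c(OC)c1)[C@H](O)c1cc(OC)c(OC)c(O[Si](C(C)C)(C(C)C)C(C)C)c1 | intermediate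
16 | mixed anhydride of 15 with isobutyl hydrogen carbonate | CC(C)COC(=O)OC(=O)[C@H](COCc1ccc(O[Si](C(C)C)(C(C)C)C(C)C)c(OC)c1)[C@H](O)c1cc(OC)c(OC)c(O[Si](C(C)C)(C(C)C)C(C)C)c1 | intermediate (not isolated)
17 | (3R,4S)-1-diazo-4-hydroxy-4-(ArB-Si)-3-{[(ArA-Si)methoxy]methyl}butan-2-one | [N-]=[N+]=CC(=O)[C@H](COCc1ccc(O[Si](C(C)C)(C(C)C)C(C)C)c(OC)c1)[C@H](O)c1cc(OC)c(OC)c(O[Si](C(C)C)(C(C)C)C(C)C)c1 | intermediate
18 | (4R,5S)-5-(ArB-Si)-4-{[(ArA-Si)methoxy]methyl}dihydrofuran-3(2H)-one | O=C1CO[C@H](c2cc(O[Si](C(C)C)(C(C)C)C(C)C)c(OC)c(OC)c2)[C@H]1COCc1ccc(O[Si](C(C)C)(C(C)C)C(C)C)c(OC)c1 | intermediate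
19 | (1S,2R,5R,6S)-2-(ArA-Si)-6-(ArB-Si)-3,7-dioxabicyclo[3.3.0]octan-1-ol | COc1cc([C@H]2OC[C@H]3[C@]2(O)CO[C@@H]3c2cc(O[Si](C(C)C)(C(C)C)C(C)C)c(OC)c(OC)c2)ccc1O[Si](C(C)C)(C(C)C)C(C)C | intermediate
20 | (1S,2R,5R,6S)-2-(ArA-Si)-6-(ArB-Si)-3,7-dioxabicyclo[3.3.0]octan-1-yl methyl oxalate | COc1cc([C@H]2OC[C@H]3[C@]2(OC(=O)C(=O)OC)CO[C@@H]3c2cc(O[Si](C(C)C)(C(C)C)C(C)C)c(OC)c(OC)c2)ccc1O[Si](C(C)C)(C(C)C)C(C)C | intermediate
21 | (1R,2S,5R,6S)-2-(ArA-Si)-6-(ArB-Si)-3,7-dioxabicyclo[3.3.0]octane | COc1cc([C@H]2OC[C@H]3[C@@H]2CO[C@@H]3c2cc(O[Si](C(C)C)(C(C)C)C(C)C)c(OC)c(OC)c2)ccc1O[Si](C(C)C)(C(C)C)C(C)C | intermediate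
22 | (1R,2S,5R,6S)-2-(4-hydroxy-3-methoxyphenyl)-6-(3-hydroxy-4,5-dimethoxyphenyl)-3,7-dioxabicyclo[3.3.0]octane | COc1cc([C@H]2OC[C@H]3[C@@H]2CO[C@@H]3c2cc(O)c(OC)c(OC)c2)ccc1O | target

## Step count and least certain steps

Total: 14 steps. Longest linear sequence: 13 steps (steps 1 to 5 and 7 to 14, from 1 to 22).

**Step 11 (key step).** The strained α-alkoxy ketone may undergo α-cleavage, or the biradical may return its hydrogen, faster than ring closure. The electron-rich aryl ring β to the carbonyl may quench the excited state, and the closure may be incompletely exo-selective. The fallback sets out from 18 and returns at 21, and replaces photochemical abstraction by radical translocation. Ketone 18 would be condensed with hydrazine to the hydrazone F1, and this treated with iodine and tetramethylguanidine (Barton vinyl iodide synthesis) to give the vinyl iodide F2, with the double bond between C1 and C8 after elimination toward the less hindered, oxygen-bearing methylene. With Bu3SnH and AIBN at high dilution in benzene at 80 °C, the C1 vinyl radical should take the hydrogen from C2 (1,5-hydrogen transfer), the benzylic C2 radical should add 5-exo to C1 of the enol ether, and the C8 radical is reduced. This gives 21 directly with hydrogen already on C1, so steps 12 and 13 fall away.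

**Step 7.** The benzylic alkoxide may be lost from the enolate by β-elimination during the slow, room-temperature soft enolisation, or facial and anti selectivity may erode with the electron-rich aldehyde. The fallback sets out from 9 and 11 and returns at 18, and moves control of C5 from the aldol to a later equilibration. Bu2BOTf and Et3N at −78 °C, a kinetic Z-boron enolate that 3-alkoxypropanoyl imides tolerate well, would give the syn adduct F3, with C6 correct (S) and C5 epimeric. The reagents of steps 8 to 10 would carry it through the peroxy acid F4, the acid F5, the mixed anhydride F6 and the diazoketone F7 to the cis-furanone F8. C5 of F8 is α to the ketone and would be equilibrated with catalytic DBU in toluene at 0 °C to the more stable trans isomer 18.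

**Step 10.** The carbenoid may be captured by the ether oxygen O3, which stands at the same distance as the hydroxyl, leading to an oxonium ylide and benzyl shift in place of O–H insertion. One step earlier, the free hydroxyl may be acylated by the mixed anhydride. The fallback sets out from 13 and returns at 18, and closes ring B by O-alkylation with no carbenoid and no activated acid. Transamination of 13 with MeNHOMe·HCl and AlMe3 would give the Weinreb amide F9, which tolerates the free hydroxyl. Chloromethyllithium, from ICH2Cl and MeLi·LiBr at −78 °C, would give the chloromethyl ketone F10. Ag2O in CH2Cl2 would then promote 5-exo-tet displacement of chloride by the C6 hydroxyl to give 18.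

**Step 13 (with step 12).** Acylation of the hindered bridgehead hydroxyl may be incomplete, and fragmentation of the tertiary oxalate in the stannane chain at 110 °C may be slow. The C1 radical may also open ring B by β-scission of C5–C6, which would give a benzylic, oxygen-stabilised radical, or undergo 1,2-aryl shift before hydrogen transfer. The fallback sets out from 19 and returns at 21, and uses a decarboxylative thiohydroxamate chain. Oxalyl chloride would convert 19 into the chlorooxalate F11. Adding this to the sodium salt of N-hydroxypyridine-2-thione with t-BuSH in benzene under visible light would form the mixed oxalate F12. Its chain decomposition, with loss of two molecules of CO2, generates the C1 radical at room temperature in the presence of a faster hydrogen donor and should give 21.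

## Further compounds

F1 | step 11 | hydrazone of 18 | NN=C1CO[C@H](c2cc(O[Si](C(C)C)(C(C)C)C(C)C)c(OC)c(OC)c2)[C@H]1COCc1ccc(O[Si](C(C)C)(C(C)C)C(C)C)c(OC)c1
F2 | step 11 | (2S,3R)-4-iodo-2-(ArB-Si)-3-{[(ArA-Si)methoxy]methyl}-2,3-dihydrofuran | IC1=CO[C@H](c2cc(O[Si](C(C)C)(C(C)C)C(C)C)c(OC)c(OC)c2)[C@H]1COCc1ccc(O[Si](C(C)C)(C(C)C)C(C)C)c(OC)c1
F3 | step 7 | (4S)-4-benzyl-3-[(2S,3S)-3-hydroxy-3-(ArB-Si)-2-{[(ArA-Si)methoxy]methyl}propanoyl]-1,3-oxazolidin-2-one | O=C(N1[C@@H](Cc2ccccc2)COC1=O)[C@@H](COCc1ccc(O[Si](C(C)C)(C(C)C)C(C)C)c(OC)c1)[C@H](O)c1cc(OC)c(OC)c(O[Si](C(C)C)(C(C)C)C(C)C)c1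
F4 | step 7 | (2S,3S)-3-hydroxy-3-(ArB-Si)-2-{[(ArA-Si)methoxy]methyl}propaneperoxoic acid | OOC(=O)[C@@H](COCc1ccc(O[Si](C(C)C)(C(C)C)C(C)C)c(OC)c1)[C@H](O)c1cc(OC)c(OC)c(O[Si](C(C)C)(C(C)C)C(C)C)c1
F5 | step 7 | (2S,3S)-3-hydroxy-3-(ArB-Si)-2-{[(ArA-Si)methoxy]methyl}propanoic acid | OC(=O)[C@@H](COCc1ccc(O[Si](C(C)C)(C(C)C)C(C)C)c(OC)c1)[C@H](O)c1cc(OC)c(OC)c(O[Si](C(C)C)(C(C)C)C(C)C)c1
F6 | step 7 | mixed anhydride of F5 with isobutyl hydrogen carbonate | CC(C)COC(=O)OC(=O)[C@@H](COCc1ccc(O[Si](C(C)C)(C(C)C)C(C)C)c(OC)c1)[C@H](O)c1cc(OC)c(OC)c(O[Si](C(C)C)(C(C)C)C(C)C)c1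
F7 | step 7 | (3S,4S)-1-diazo-4-hydroxy-4-(ArB-Si)-3-{[(ArA-Si)methoxy]methyl}butan-2-one | [N-]=[N+]=CC(=O)[C@@H](COCc1ccc(O[Si](C(C)C)(C(C)C)C(C)C)c(OC)c1)[C@H](O)c1cc(OC)c(OC)c(O[Si](C(C)C)(C(C)C)C(C)C)c1
F8 | step 7 | (4S,5S)-5-(ArB-Si)-4-{[(ArA-Si)methoxy]methyl}dihydrofuran-3(2H)-one (cis) | O=C1CO[C@H](c2cc(O[Si](C(C)C)(C(C)C)C(C)C)c(OC)c(OC)c2)[C@@H]1COCc1ccc(O[Si](C(C)C)(C(C)C)C(C)C)c(OC)c1
F9 | step 10 | (2R,3S)-3-hydroxy-N-methoxy-N-methyl-3-(ArB-Si)-2-{[(ArA-Si)methoxy]methyl}propanamide | CON(C)C(=O)[C@H](COCc1ccc(O[Si](C(C)C)(C(C)C)C(C)C)c(OC)c1)[C@H](O)c1cc(OC)c(OC)c(O[Si](C(C)C)(C(C)C)C(C)C)c1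
F10 | step 10 | (3R,4S)-1-chloro-4-hydroxy-4-(ArB-Si)-3-{[(ArA-Si)methoxy]methyl}butan-2-one | ClCC(=O)[C@H](COCc1ccc(O[Si](C(C)C)(C(C)C)C(C)C)c(OC)c1)[C@H](O)c1cc(OC)c(OC)c(O[Si](C(C)C)(C(C)C)C(C)C)c1
F11 | step 13 | (1S,2R,5R,6S)-2-(ArA-Si)-6-(ArB-Si)-3,7-dioxabicyclo[3.3.0]octan-1-yl chlorooxoacetate | COc1cc([C@H]2OC[C@H]3[C@]2(OC(=O)C(=O)Cl)CO[C@@H]3c2cc(O[Si](C(C)C)(C(C)C)C(C)C)c(OC)c(OC)c2)ccc1O[Si](C(C)C)(C(C)C)C(C)C
F12 | step 13 | mixed oxalate of 19 with N-hydroxypyridine-2-thione | COc1cc([C@H]2OC[C@H]3[C@]2(OC(=O)C(=O)ON4C=CC=CC4=S)CO[C@@H]3c2cc(O[Si](C(C)C)(C(C)C)C(C)C)c(OC)c(OC)c2)ccc1O[Si](C(C)C)(C(C)C)C(C)C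
A1 | alternative 1 | trans-α-(hydroxybenzyl)-β-(2-aryl-1,3-dithian-2-yl)-γ-menthyloxy butyrolactone, benzyl-protected phenols (C2 carbinol as one epimer) | COc1cc([C@@H](O)[C@H]2C(=O)O[C@@H](O[C@@H]3C[C@H](C)CC[C@H]3C(C)C)[C@@H]2C2(SCCCS2)c2cc(OCc3ccccc3)c(OC)c(OC)c2)ccc1OCc1ccccc1
A2 | alternative 1 | (5R)-5-[(1R,2S,5R)-menthyloxy]furan-2(5H)-one | O=C1C=C[C@H](O[C@@H]2C[C@H](C)CC[C@H]2C(C)C)O1
A3 | alternative 1 | 2-lithio-2-[3-(benzyloxy)-4,5-dimethoxyphenyl]-1,3-dithiane | [Li]C1(SCCCS1)c1cc(OCc2ccccc2)c(OC)c(OC)c1
A4 | alternative 1 | 4-(benzyloxy)-3-methoxybenzaldehyde | O=Cc1ccc(OCc2ccccc2)c(OC)c1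
A5 | alternative 2 | all-trans methyl 2-aryl-3-aryl-4-(silyloxymethyl)cyclobutane-1-carboxylate, tert-butyldimethylsilyl ethers | COc1cc([C@H]2[C@H](c3cc(O[Si](C)(C)C(C)(C)C)c(OC)c(OC)c3)[C@@H](CO[Si](C)(C)C(C)(C)C)[C@@H]2C(=O)OC)ccc1O[Si](C)(C)C(C)(C)C
A6 | alternative 2 | methyl (E)-3-[4-(tert-butyldimethylsilyloxy)-3-methoxyphenyl]acrylate | COC(=O)/C=C/c1ccc(O[Si](C)(C)C(C)(C)C)c(OC)c1
A7 | alternative 2 | (E)-3-[3-(tert-butyldimethylsilyloxy)-4,5-dimethoxyphenyl]allyl tert-butyldimethylsilyl ether | COc1cc(/C=C/CO[Si](C)(C)C(C)(C)C)cc(O[Si](C)(C)C(C)(C)C)c1OC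
A8 | alternative 3 | 2,6-diaryl-3,7-dioxabicyclo[3.3.0]octane-4,8-dione, bis(tert-butyldimethylsilyl) ether | COc1cc([C@H]2OC(=O)[C@H]3[C@@H]2C(=O)O[C@@H]3c2cc(O[Si](C)(C)C(C)(C)C)c(OC)c(OC)c2)ccc1O[Si](C)(C)C(C)(C)C
A9 | alternative 3 | (4S,8S)-4,8-diaryl-1,5-dioxocane-2,6-dione, bis(tert-butyldimethylsilyl) ether | COc1cc([C@@H]2CC(=O)O[C@H](c3cc(O[Si](C)(C)C(C)(C)C)c(OC)c(OC)c3)CC(=O)O2)ccc1O[Si](C)(C)C(C)(C)C
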